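**Retrosynthetic overview**

1. Endgame (C–O bonds only): the C5 side-chain senecioate and the C3 isovalerate are installed by acylation; the 2-(3-oxoprop-1-en-2-yl) group comes from an isopropenyl group by allylic oxidation, and the isopropenyl group from a 2-hydroxypropan-2-yl group by dehydration.
2. Key disconnection: the dihydrofuran ring of the resulting cis-diol is opened at O1–C2 and C3a–C3, giving an ortho-lithiated phenoxide (benzene ring with O1 in place) and (S)-3,3-dimethyloxirane-2-carbaldehyde.
3. Enabling feature: in the O1–C2–C3–C3a part of the five-membered ring, C3 carries an oxygen (an aldehyde-derived carbinol), C2 carries O1 and sits next to an exocyclic carbon that can carry oxygen (so C2 and that carbon map onto an oxirane), and C3a is ortho to O1. The phenol can therefore act as a C,O-dinucleophile on a 1,2-dielectrophile.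
4. Stereochemistry: the side-chain (S) centre comes from a ketoreductase reduction and the oxirane centre from a Sharpless epoxidation; C3 is set by anti-selective addition to the epoxy aldehyde and C2 by invertive oxirane opening (anti adduct gives the 2,3-cis ring).
5. Ring order: the benzene ring is bought, the oxirane is a temporary ring (made in step 3, consumed in step 5), and the dihydrofuran ring is the only ring of the target that is built (step 5).

Key step: step 5

Remark: the SMILES is read as the 2,3-cis (2R,3R)-2,3-dihydrobenzofuran with an (S)-configured C5 side-chain carbinol; step 5 is run in one flask without isolation of intermediates.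

**Route**

Step 1
Reactants: 1 1-(3-bromo-4-hydroxyphenyl)ethan-1-one
Product: 2 2-bromo-4-[(1S)-1-hydroxyethyl]phenol
Conditions: Prelog-selective NADPH-dependent ketoreductase (alcohol dehydrogenase), NADP+ (cat.), i-PrOH, phosphate buffer pH 7, 30 °C
Reagents that add atoms: none
Why: Enzymatic asymmetric ketone reduction; ketoreductases of the Prelog type deliver hydride to one face of aryl methyl ketones and should give the (S)-carbinol directly on the unprotected bromophenol.

Step 2
Reactants: 2 2-bromo-4-[(1S)-1-hydroxyethyl]phenol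
Product: 4 2-bromo-4-[(1S)-1-{[tert-butyl(dimethyl)silyl]oxy}ethyl]phenol, via bis-silyl ether 3 (not isolated)
Conditions: TBSCl (2.2 equiv), imidazole, DMF, rt; then MeOH, K2CO3 (cat.), rt
Reagents that add atoms: tert-butyldimethylsilyl chloride, CC(C)(C)[Si](C)(C)Cl
Why: Exhaustive silylation followed by selective methanolysis of the aryl silyl ether; the bromophenoxide is a far better leaving group than the secondary alkoxide, so only the phenol should be set free.

Step 3
Reactants: 5 3-methylbut-2-en-1-ol (prenol)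
Product: 6 [(2R)-3,3-dimethyloxiran-2-yl]methanol
Conditions: Ti(Oi-Pr)4 (cat.), D-(−)-diisopropyl tartrate (cat.), t-BuOOH, 4 Å MS, CH2Cl2, −20 °C
Reagents that add atoms: tert-butyl hydroperoxide, CC(C)(C)OO
Why: Sharpless asymmetric epoxidation; with the D-(−)-tartrate the oxygen is delivered to the alkene face that gives the (R)-epoxy alcohol, the stereocentre that later defines C2.

Step 4
Reactants: 6 [(2R)-3,3-dimethyloxiran-2-yl]methanol
Product: 7 (2S)-3,3-dimethyloxirane-2-carbaldehyde
Conditions: TPAP (cat.), NMO, 4 Å MS, CH2Cl2, rt; filtration through silica, careful concentration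
Reagents that add atoms: none
Why: Ley–Griffith oxidation is neutral and non-aqueous, so the acid-sensitive trisubstituted oxirane and its non-enolisable α-centre should be preserved (the descriptor changes from R to S only because of CIP priorities).

Step 5
Reactants: 4 2-bromo-4-[(1S)-1-{[tert-butyl(dimethyl)silyl]oxy}ethyl]phenol; 7 (2S)-3,3-dimethyloxirane-2-carbaldehyde
Product: 10 (2S,3R)-5-[(1S)-1-{[tert-butyl(dimethyl)silyl]oxy}ethyl]-2-(2-hydroxypropan-2-yl)-2,3-dihydro-1-benzofuran-3-ol (2,3-cis), via C-lithiated lithium phenoxide 8 (not isolated), via anti epoxy alkoxide 9 (not isolated)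
Conditions: n-BuLi (1.0 equiv), THF, −78 °C; t-BuLi (2.0 equiv), −78 °C; 7, −78 °C; then MeOH, −78 → 40 °C; aq. NH4Cl
Reagents that add atoms: none
Why: Bromine–lithium exchange on the lithium phenoxide gives the C-lithiated phenoxide 8, whose aryl carbon adds 1,2 to the aldehyde of 7 (C3a–C3 bond, C3 stereocentre) and whose phenoxide oxygen then opens the oxirane at its CH carbon with inversion once the mixture is warmed in the presence of methanol (O1–C2 bond, C2 stereocentre), so that a formal (3+2) annulation of a phenol C,O-dinucleophile with a 1,2-dielectrophile results. The closest known reaction types are the anti-selective addition of organolithium reagents to α,β-epoxy aldehydes and the base-mediated closure of o-(2,3-epoxy-3-methylbutyl)phenols to 2-(2-hydroxypropan-2-yl)-2,3-dihydrobenzofurans. The dihydrofuran ring closes in the 5-exo-tet mode at the secondary oxirane carbon, which under basic, Lewis-acid-free conditions is preferred over 6-endo attack at the tertiary carbon. C3 is controlled by the oxirane stereocentre of 7 through a polar Felkin–Anh (Cornforth) transition state in which the aryl group enters anti to the oxirane C–O bond, a preference that the 3,3-disubstitution of the oxirane is expected to reinforce, giving the anti (R,R) adduct 9; C2 is controlled by stereospecific SN2 inversion of that same oxirane carbon, and anti adduct plus inversion corresponds to the 2,3-cis ring. The step needs chemoselectivity for the aldehyde over the oxirane (secured at −78 °C), facial selectivity (secured by the α-heteroatom of 7 in coordinating THF, where chelation is weak) and ring closure by the phenoxide instead of the benzylic alkoxide (secured by the higher acidity of the phenol, which leaves the phenoxide as the dominant anion in methanol, and by the rigid aryl tether).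

Step 6
Reactants: 10 (2S,3R)-5-[(1S)-1-{[tert-butyl(dimethyl)silyl]oxy}ethyl]-2-(2-hydroxypropan-2-yl)-2,3-dihydro-1-benzofuran-3-ol
Product: 11 (2S,3R)-5-[(1S)-1-{[tert-butyl(dimethyl)silyl]oxy}ethyl]-2-(2-hydroxypropan-2-yl)-2,3-dihydro-1-benzofuran-3-yl 3-methylbutanoate
Conditions: 3-methylbutanoyl chloride, pyridine, DMAP (cat.), CH2Cl2, 0 °C
Reagents that add atoms: 3-methylbutanoyl chloride (isovaleryl chloride), CC(C)CC(=O)Cl
Why: DMAP-catalysed acylation (Steglich-type acyl transfer) of the secondary benzylic alcohol with retention; the tertiary alcohol is too hindered to react under these conditions.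

Step 7
Reactants: 11 (2S,3R)-5-[(1S)-1-{[tert-butyl(dimethyl)silyl]oxy}ethyl]-2-(2-hydroxypropan-2-yl)-2,3-dihydro-1-benzofuran-3-yl 3-methylbutanoate
Product: 12 (2R,3R)-5-[(1S)-1-{[tert-butyl(dimethyl)silyl]oxy}ethyl]-2-(prop-1-en-2-yl)-2,3-dihydro-1-benzofuran-3-yl 3-methylbutanoate
Conditions: Burgess reagent, toluene, 60 °C
Reagents that add atoms: none
Why: Burgess dehydration; the tertiary sulfamate should eliminate toward one of the six methyl hydrogens in preference to the single C2–H, which is inductively deactivated by O1, giving the isopropenyl group without touching C2 or C3 (the C2 descriptor changes only through CIP priorities).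

Step 8
Reactants: 12 (2R,3R)-5-[(1S)-1-{[tert-butyl(dimethyl)silyl]oxy}ethyl]-2-(prop-1-en-2-yl)-2,3-dihydro-1-benzofuran-3-yl 3-methylbutanoate
Product: 14 (2R,3R)-5-[(1S)-1-{[tert-butyl(dimethyl)silyl]oxy}ethyl]-2-(3-oxoprop-1-en-2-yl)-2,3-dihydro-1-benzofuran-3-yl 3-methylbutanoate, via allylic alcohol 13 (not isolated)
Conditions: SeO2 (0.3 equiv), t-BuOOH, CH2Cl2, rt; then MnO2, CH2Cl2, rt
Reagents that add atoms: selenium dioxide, O=[Se]=O; tert-butyl hydroperoxide, CC(C)(C)OO (terminal oxidant that restores the selenium reagent)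
Why: Sharpless-type catalytic SeO2 allylic oxidation (ene reaction, then [2,3]-sigmatropic shift) should functionalise the methyl group of the 1,1-disubstituted alkene (CH3 preferred over the CH at C2), and MnO2 then oxidises the allylic alcohol to the enal; no stereocentre is involved and the senecioate is not yet present.

Step 9
Reactants: 14 (2R,3R)-5-[(1S)-1-{[tert-butyl(dimethyl)silyl]oxy}ethyl]-2-(3-oxoprop-1-en-2-yl)-2,3-dihydro-1-benzofuran-3-yl 3-methylbutanoate
Product: 15 (2R,3R)-5-[(1S)-1-hydroxyethyl]-2-(3-oxoprop-1-en-2-yl)-2,3-dihydro-1-benzofuran-3-yl 3-methylbutanoate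
Conditions: HF·pyridine, pyridine, THF, 0 °C → rt
Reagents that add atoms: none
Why: Fluoride-mediated desilylation under pyridine-buffered conditions, chosen to avoid ionisation of the p-alkoxybenzylic position and base-induced loss of the C3 ester.

Step 10
Reactants: 15 (2R,3R)-5-[(1S)-1-hydroxyethyl]-2-(3-oxoprop-1-en-2-yl)-2,3-dihydro-1-benzofuran-3-yl 3-methylbutanoate
Product: 16 (1S)-1-[(2R,3R)-3-[(3-methylbutanoyl)oxy]-2-(3-oxoprop-1-en-2-yl)-2,3-dihydro-1-benzofuran-5-yl]ethyl 3-methylbut-2-enoate (CNP0325942.1)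
Conditions: 3-methylbut-2-enoyl chloride, pyridine, CH2Cl2, 0 °C
Reagents that add atoms: 3-methylbut-2-enoyl chloride (senecioyl chloride), CC(C)=CC(=O)Cl
Why: Esterification with the acid chloride in pyridine (no trialkylamine, to avoid vinylketene formation and deconjugation of the senecioyl group) proceeds with retention at the carbinol centre.

**Compound list**

1 | 1-(3-bromo-4-hydroxyphenyl)ethan-1-one | CC(=O)c1ccc(O)c(Br)c1 | starting material
2 | 2-bromo-4-[(1S)-1-hydroxyethyl]phenol | C[C@H](O)c1ccc(O)c(Br)c1 | intermediate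
3 | {2-bromo-4-[(1S)-1-{[tert-butyl(dimethyl)silyl]oxy}ethyl]phenoxy}(tert-butyl)dimethylsilane (bis-silyl ether) | C[C@H](O[Si](C)(C)C(C)(C)C)c1ccc(O[Si](C)(C)C(C)(C)C)c(Br)c1 | intermediate
4 | 2-bromo-4-[(1S)-1-{[tert-butyl(dimethyl)silyl]oxy}ethyl]phenol | C[C@H](O[Si](C)(C)C(C)(C)C)c1ccc(O)c(Br)c1 | intermediate
5 | 3-methylbut-2-en-1-ol (prenol) | CC(C)=CCO | starting material
6 | [(2R)-3,3-dimethyloxiran-2-yl]methanol | OC[C@H]1OC1(C)C | intermediate
7 | (2S)-3,3-dimethyloxirane-2-carbaldehyde | O=C[C@H]1OC1(C)C | intermediate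
8 | lithium 4-[(1S)-1-{[tert-butyl(dimethyl)silyl]oxy}ethyl]-2-lithiophenolate (C-lithiated lithium phenoxide) | [Li]Oc1ccc([C@H](C)O[Si](C)(C)C(C)(C)C)cc1[Li] | intermediate
9 | dilithium salt of (R)-[(2R)-3,3-dimethyloxiran-2-yl]{2-hydroxy-5-[(1S)-1-{[tert-butyl(dimethyl)silyl]oxy}ethyl]phenyl}methanol (anti epoxy alkoxide) | [Li]Oc1ccc([C@H](C)O[Si](C)(C)C(C)(C)C)cc1[C@H]([C@H]1OC1(C)C)O[Li] | intermediate
10 | (2S,3R)-5-[(1S)-1-{[tert-butyl(dimethyl)silyl]oxy}ethyl]-2-(2-hydroxypropan-2-yl)-2,3-dihydro-1-benzofuran-3-ol | CC(C)(O)[C@H]1Oc2ccc([C@H](C)O[Si](C)(C)C(C)(C)C)cc2[C@H]1O | intermediate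
11 | (2S,3R)-5-[(1S)-1-{[tert-butyl(dimethyl)silyl]oxy}ethyl]-2-(2-hydroxypropan-2-yl)-2,3-dihydro-1-benzofuran-3-yl 3-methylbutanoate | CC(C)(O)[C@H]1Oc2ccc([C@H](C)O[Si](C)(C)C(C)(C)C)cc2[C@H]1OC(=O)CC(C)C | intermediate
12 | (2R,3R)-5-[(1S)-1-{[tert-butyl(dimethyl)silyl]oxy}ethyl]-2-(prop-1-en-2-yl)-2,3-dihydro-1-benzofuran-3-yl 3-methylbutanoate | C=C(C)[C@H]1Oc2ccc([C@H](C)O[Si](C)(C)C(C)(C)C)cc2[C@H]1OC(=O)CC(C)C | intermediate
13 | (2R,3R)-5-[(1S)-1-{[tert-butyl(dimethyl)silyl]oxy}ethyl]-2-(3-hydroxyprop-1-en-2-yl)-2,3-dihydro-1-benzofuran-3-yl 3-methylbutanoate | C=C(CO)[C@H]1Oc2ccc([C@H](C)O[Si](C)(C)C(C)(C)C)cc2[C@H]1OC(=O)CC(C)C | intermediate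
14 | (2R,3R)-5-[(1S)-1-{[tert-butyl(dimethyl)silyl]oxy}ethyl]-2-(3-oxoprop-1-en-2-yl)-2,3-dihydro-1-benzofuran-3-yl 3-methylbutanoate | C=C(C=O)[C@H]1Oc2ccc([C@H](C)O[Si](C)(C)C(C)(C)C)cc2[C@H]1OC(=O)CC(C)C | intermediate
15 | (2R,3R)-5-[(1S)-1-hydroxyethyl]-2-(3-oxoprop-1-en-2-yl)-2,3-dihydro-1-benzofuran-3-yl 3-methylbutanoate | C=C(C=O)[C@H]1Oc2ccc([C@H](C)O)cc2[C@H]1OC(=O)CC(C)C | intermediate
16 | (1S)-1-[(2R,3R)-3-[(3-methylbutanoyl)oxy]-2-(3-oxoprop-1-en-2-yl)-2,3-dihydro-1-benzofuran-5-yl]ethyl 3-methylbut-2-enoate | C=C(C=O)[C@H]1Oc2ccc([C@H](C)OC(=O)C=C(C)C)cc2[C@H]1OC(=O)CC(C)C | target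

**Step count and risks**

Total step count: 10. Longest linear sequence: 8 steps (steps 1, 2, 5–10; the branch through steps 3 and 4 is equally long).

Steps most likely to fail:

Step 5 (key step). What may go wrong is erosion of facial selectivity in the aryllithium addition, with lithium chelation between the formyl and oxirane oxygens competing with the polar Felkin–Anh mode. Because C2 is fixed by the invertive ring closure, this would give C3 epimers of 10; a lesser risk is 6-endo closure at the tertiary oxirane carbon. Fallback: setting out from 10 as the C3-epimeric mixture, the benzylic carbinol is oxidised with MnO2 in CH2Cl2 to the single ketone (2R)-5-[(1S)-1-{[tert-butyl(dimethyl)silyl]oxy}ethyl]-2-(2-hydroxypropan-2-yl)-1-benzofuran-3(2H)-one F1. The ketone is then reduced at −78 °C with NaBH4/CeCl3 in MeOH, hydride adding to the face opposite to the C2 substituent, which returns to the cis-diol 10. C3 is then set by substrate-controlled ketone reduction instead of by the addition.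

Step 7. What may go wrong is elimination in the wrong direction (toward C2–H, followed by loss of the ester and aromatisation to the benzofuran), or participation of the cis ester carbonyl in the ionisation of the tertiary sulfamate with acyl shift. Fallback: setting out from 10, the secondary hydroxyl is silylated (TESCl, imidazole, CH2Cl2) to the triethylsilyl ether 2-[(2S,3R)-5-[(1S)-1-{[tert-butyl(dimethyl)silyl]oxy}ethyl]-3-[(triethylsilyl)oxy]-2,3-dihydro-1-benzofuran-2-yl]propan-2-ol F2. The tertiary alcohol is dehydrated with Martin sulfurane (CH2Cl2, 0 °C) to the isopropenyl compound tert-butyl(dimethyl){(1S)-1-[(2R,3R)-2-(prop-1-en-2-yl)-3-[(triethylsilyl)oxy]-2,3-dihydro-1-benzofuran-5-yl]ethoxy}silane F3. The triethylsilyl group is removed selectively (PPTS, MeOH, 0 °C) to the cis-alcohol (2R,3R)-5-[(1S)-1-{[tert-butyl(dimethyl)silyl]oxy}ethyl]-2-(prop-1-en-2-yl)-2,3-dihydro-1-benzofuran-3-ol F4, and F4 is acylated with 3-methylbutanoyl chloride/pyridine, which comes back to the route at 12. The elimination is thereby carried out next to a non-participating ether and the ester is introduced only afterwards.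

Step 8. What may go wrong is the ene reaction taking the wrong allylic hydrogen (C2–H), incomplete or over-oxidation, and acid-promoted loss of the C3 ester by selenous acid. Fallback: setting out from 12, selenium-catalysed ene-type chlorination (NCS, PhSeCl cat., CH2Cl2) gives the allylic chloride (2R,3R)-5-[(1S)-1-{[tert-butyl(dimethyl)silyl]oxy}ethyl]-2-(3-chloroprop-1-en-2-yl)-2,3-dihydro-1-benzofuran-3-yl 3-methylbutanoate F5. F5 is oxidised with N-methylmorpholine N-oxide (NaI cat., MeCN; Ganem/Kornblum-type) to the enal 14, where the route is rejoined.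

Further compounds

F1 | step 5 | (2R)-5-[(1S)-1-{[tert-butyl(dimethyl)silyl]oxy}ethyl]-2-(2-hydroxypropan-2-yl)-1-benzofuran-3(2H)-one | CC(C)(O)[C@H]1Oc2ccc([C@H](C)O[Si](C)(C)C(C)(C)C)cc2C1=O
F2 | step 7 | 2-[(2S,3R)-5-[(1S)-1-{[tert-butyl(dimethyl)silyl]oxy}ethyl]-3-[(triethylsilyl)oxy]-2,3-dihydro-1-benzofuran-2-yl]propan-2-ol | CC(C)(O)[C@H]1Oc2ccc([C@H](C)O[Si](C)(C)C(C)(C)C)cc2[C@H]1O[Si](CC)(CC)CC
F3 | step 7 | tert-butyl(dimethyl){(1S)-1-[(2R,3R)-2-(prop-1-en-2-yl)-3-[(triethylsilyl)oxy]-2,3-dihydro-1-benzofuran-5-yl]ethoxy}silane | C=C(C)[C@H]1Oc2ccc([C@H](C)O[Si](C)(C)C(C)(C)C)cc2[C@H]1O[Si](CC)(CC)CC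
F4 | step 7 | (2R,3R)-5-[(1S)-1-{[tert-butyl(dimethyl)silyl]oxy}ethyl]-2-(prop-1-en-2-yl)-2,3-dihydro-1-benzofuran-3-ol | C=C(C)[C@H]1Oc2ccc([C@H](C)O[Si](C)(C)C(C)(C)C)cc2[C@H]1O
F5 | step 8 | (2R,3R)-5-[(1S)-1-{[tert-butyl(dimethyl)silyl]oxy}ethyl]-2-(3-chloroprop-1-en-2-yl)-2,3-dihydro-1-benzofuran-3-yl 3-methylbutanoate | C=C(CCl)[C@H]1Oc2ccc([C@H](C)O[Si](C)(C)C(C)(C)C)cc2[C@H]1OC(=O)CC(C)C
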